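- Early on, the flask ran on a feed: reagent in the second phase crossed into the reaction phase, and starting material, the limiting reagent at 0.40 M against 1.20 M, waited for it, so I kept the books on starting material.

starting material 0.40 M; reagent in the second phase 1.20 M; protic impurity 0.200 M; time 15 h; volume of the second phase over the first 0.50

    target ⇌ isomer of the product (K1 = 1.7, k1 = 2.9 × 10⁻⁶ s⁻¹)
    reagent in the reaction phase ⇌ reagent in the second phase, rate k2*([reagent in the reaction phase] - [reagent in the second phase]/K2) per volume of the first phase (K2 = 1.4, k2 = 4.3 × 10⁻⁶ s⁻¹)
    starting material + protic impurity → quenched substrate (k3 = 1.2 × 10⁻⁵ M⁻¹ s⁻¹)
    starting material + reagent in the reaction phase ⇌ target (K4 = 0.81 M⁻¹, k4 = 9.9 × 10⁻⁴ M⁻¹ s⁻¹)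
    reagent in the reaction phase + target → over-reacted product (k5 = 0.0014 M⁻¹ s⁻¹)

- in the second phase: reagent in the second phase; everything else is in the first
- charges count per volume of the first phase; a concentration in a rate is the amount of a species over the volume of its own phase; every rate counts per litre of the first phase
- run time (flask): 15 h

1. amount of target at 15 h, in percent of the starting material charged
2. part of the starting material charged that has reacted at 15 h

- Delivery: I ignored the back-flow and let the second phase empty first-order, which put 0.339 M of reagent across by 15 h.
- Target: it can fall back or go on to over-reacted product. I set aside its passing into isomer of the product, whose forward half-life of 66 h is longer than the 15 h run. I carried g, the second exit over the first per molar of reagent in the reaction phase, 1.15 M⁻¹. With the two exits balancing the making of target, c(target) = 0.81 M⁻¹ · c(reagent in the reaction phase) · c(starting material) / (1 + g · c(reagent in the reaction phase)).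
- Standing reagent: each over-reacted product carries two reagent units, so I set the opening feed against twice the over-reaction at the charged starting material, which gave c(reagent in the reaction phase) near 0.0901 M.
- Over-reacted product: half of the delivered reagent not left standing, with the single unit held in target set aside, made 0.124 M.
- Quenched substrate: the opening rate, held throughout, made 0.0518 M.
- Closing: target stood at 0.0662 of free starting material, so, with isomer of the product set aside, the books closed with 0.210 M free. That meant 3.47% target and 47.5% reacted.
- The forecast said 4.2% (3.5% to 5%) and 44% (39% to 49%), holding that “over-reaction holds the reagent near 0.1 M”. That was more target and less conversion than my books showed.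
- The flask gave 4.33% target with 40.0% reacted, and at 15.0 h target was being made at 0.938 of the rate at which it was used up. With the 0.0986 M of reagent in the reaction phase and 60.0% of starting material standing in this flask, g returned 4.30% target. In the neighbour flask charged with 0.10 M of starting material, 0.201 M of reagent in the reaction phase and 32.7% of starting material returned 4.32%, and that flask held 4.41%.

The rate constants are assumed.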